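## The problem

The target 23 is a 1-aryltetralin cyclolignan, numbered here as a tetralin. Ring B (C1–C4, C4a, C8a) is fused to ring A (H at C5, OMe at C6 and C8, OH at C7). C1 carries ring C (4-hydroxy-3,5-dimethoxyphenyl), and C2 and C3 carry the hydroxymethyl carbons C9 and C9'. A synthesis must close ring B and set three contiguous stereocentres, 1S, 2R and 3R, which are all trans and all pseudo-equatorial on the half-chair. Because this is the relaxed arrangement, one centre can pass its configuration to the other two through a chair-like ring closure. C3, a plain CH between two CH2 groups, is the centre most easily made with an auxiliary. The two 2,6-dimethoxyphenol units are the fragile part: periodate, ozone and other oxidants attack them, and C1, doubly benzylic and para to a phenol, can ionise or form a quinone methide. Both phenols therefore stay masked to the last step. The enabling feature is that C1 is bonded only to C8a of ring A, to the ipso carbon of ring C and to C2, and that ring C plus C1 is the skeleton of syringaldehyde. C1 can thus arrive as an aldehyde carbon that is attacked twice, first by ring A and then by C2. Before ring closure the two free positions of ring A are equivalent, each ortho to one OMe and para to the other, so electrophilic substitution there has no regiochemical choice.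

## Retrosynthesis

**23 from 22.** The three O–benzyl bonds are cut last. Both phenols and the C9' hydroxyl travel as benzyl ethers, which tolerate TiCl4, BF3·OEt2, organometallics and periodate, and fall together in one hydrogenolysis. The electron-rich free phenols then appear only under reducing conditions.

**22 from 21 from 19.** The C9 hydroxymethyl group is traced through aldehyde 21 to the vinyl group of 19; the C=C bond is cleaved and the terminal carbon is lost. This turns the C2 substituent into exactly the residue an allylsilane leaves behind. Free 2,6-dimethoxyphenols would not survive periodate, which is one reason ring C is carried as its benzyl ether from 16 onward.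

**19 from 14 and 16 (key disconnection).** Both bonds from C1 into ring B are cut, C1–C8a and C1–C2. Cutting only C1–C8a (the classical cyclisation) would need an open chain with C1–C2–C3 already assembled and two centres set. Cutting both reduces C1 to the carbonyl carbon of 4-O-benzylsyringaldehyde 16 and leaves allylsilane 14, which has no ring and a single stereocentre. The forward reaction must arylate the aldehyde with ring A, ionise the diarylmethanol 17 to cation 18, and close ring B through the allylsilane γ-carbon. It requires ring A to react with the aldehyde before the allylsilane does. The benzyl ether in 16 (in place of the free phenol) also keeps the Lewis acid from being consumed with release of protic acid, which would protodesilylate 14.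

**16 from 15.** One O-benzylation of syringaldehyde.

**14 from 13 from 12.** The C(sp2)–CH2Si bond is cut to (E)-alkenyl iodide 13 and Me3SiCH2MgCl, and the C=C bond of 13 to aldehyde 12 by a chromium olefination. A single olefination with Ph3P=CHCH2SiMe3 would be shorter, but an unstabilised ylide gives Z-rich mixtures. The ring closure needs the pure (E)-isomer: the silyl group must lie anti to the forming bond, on the alkene face where the equatorial C9' group sits, and only in the (E)-isomer is CH2SiMe3 remote from it.

**12 from 11 from 10; 10 from 7 and 8.** After two redox adjustments the C3–C9' bond is cut. C9' comes from benzyl chloromethyl ether 8 in an auxiliary-controlled alkylation of imide 7. The other possible cut, C3–C4 with a benzylic bromide, would need a β-alkoxy acyl enolate prone to elimination.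

**7 from 4 and 5; 4 from 2 from 1.** Imide 7 is the acylation product of (R)-4-benzyl-2-oxazolidinone 5 with acid 4. Acid 4 comes from sinapic acid 1 by hydrogenation (to 2) and benzylation.

## Roads not taken

**Alternative 1:** Intramolecular nitrile oxide cycloaddition. The cut is C3–C4, together with a temporary O–C9' bond. Oxidation of the ring A aldoxime A2 with NaOCl would generate the nitrile oxide at C4, which adds to the vinyl group on C2 and closes ring B as the fused isoxazoline A1.
- Merits: every step is of a known type, the tether enforces regiochemistry, C9' arrives already oxygenated and no carbon is discarded. In this last respect it is better than the chosen plan.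
- Weak points: A2 must already carry C1 and C2 as an open-chain pair of centres, one a diarylmethine with two electronically similar aryl groups. Ring A must also carry an ortho formyl group beside that crowded substituent, so making A2 is longer than making 14.
- C4 emerges at the ketone oxidation level and must be brought down to CH2 after N–O cleavage (H2, Raney Ni, then benzylic deoxygenation). C3 is set by the fused transition state and may need equilibration α to the C4 ketone.
- Comparison: the chosen plan sets against the safer precedent of this road its convergence (ring C enters in the ring-forming step) and the need to make only one stereocentre beforehand.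

**Alternative 2:** Rhodium-catalysed arylative annulation. The cuts are C1–C8a and C2–C3. With [Rh(OH)(cod)]2 and BINAP, ring A boronic acid A4 would add across aryl propiolate A5; the alkenylrhodium would insert the tethered allylic ether and expel methoxide, giving dihydronaphthalene ester A3 with the C3 centre set.
- Merits: absolute configuration comes from a catalyst, not a stoichiometric auxiliary, and the union is convergent. On both counts it is more economical than the chosen plan.
- Weak points: A4 is a 2,6-disubstituted, electron-rich arylboronic acid, a class that transmetalates slowly and protodeboronates readily.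
- C1 and C2 remain to be set by reducing a tetrasubstituted C1=C2 alkene that lies beside the C8 methoxy group. Syn hydrogenation would give the all-cis isomer and needs epimerisation at C2, after the vinyl group has been processed.
- Comparison: the chosen plan sets against the catalytic asymmetry of this road the fact that its ring closure delivers C1 and C2 directly, in the trans,trans arrangement and at the final oxidation level, using the innate nucleophilicity of ring A and no metalated ring A.

**Alternative 3:** Benzocyclobutene opening and Diels–Alder addition. The cuts are C1–C2 and C3–C4. Heating racemic 1-arylbenzocyclobutene A7 with the bis-lactate fumarate A8 would open the four-membered ring to an (E)-ortho-quinodimethane, which adds the fumarate to give diester A6.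
- Merits: ring B and all three centres form in one step, the fumarate geometry fixes the 2,3-trans relation, both C9 and C9' arrive as esters, and the end game is only reduction and debenzylation. That end game is shorter than the chosen one and wastes no carbon.
- Weak points: A7, with this substitution pattern, needs a multistep synthesis of its own. Absolute control rests on the facial bias of lactate esters at the temperature of a thermal ring opening, where such bias is weak. The endo/exo choice decides the C1/C2 relation, and C1 cannot be corrected afterwards.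
- Comparison: the chosen plan sets against the shorter end game of this road a reliably installed C3 centre that relays to C2 and C1, and building blocks available in a few conventional steps.

Key step: step 10

## Route

Step 1
Reactants: 1 sinapic acid
Product: 2 3-(4-hydroxy-3,5-dimethoxyphenyl)propanoic acid
Conditions: H2 (1 atm), Pd/C, MeOH, rt
Reagents that add atoms: none
Why: Catalytic hydrogenation of the cinnamic C=C bond; arene, phenol and acid are inert, and reducing before benzylation avoids hydrogenolysis of a benzyl ether.

Step 2
Reactants: 2 3-(4-hydroxy-3,5-dimethoxyphenyl)propanoic acid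
Product: 4 3-[4-(benzyloxy)-3,5-dimethoxyphenyl]propanoic acid, via benzyl ester 3 (not isolated)
Conditions: BnBr, K2CO3, DMF, 60 °C; then NaOH, MeOH/H2O, 60 °C; HCl
Reagents that add atoms: benzyl bromide, BrCc1ccccc1; sodium hydroxide, [Na+].[OH-]
Why: Williamson benzylation of phenoxide and carboxylate, then saponification of the benzyl ester in the same flask; the aryl benzyl ether is stable to hydroxide.

Step 3
Reactants: 4 3-[4-(benzyloxy)-3,5-dimethoxyphenyl]propanoic acid; 5 (R)-4-benzyl-2-oxazolidinone
Product: 7 (4R)-4-benzyl-3-{3-[4-(benzyloxy)-3,5-dimethoxyphenyl]propanoyl}-1,3-oxazolidin-2-one, via mixed pivalic anhydride 6 (not isolated)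
Conditions: PivCl, Et3N, THF, −20 °C; then 5, LiCl, −20 °C to rt
Reagents that add atoms: none
Why: N-Acylation of the oxazolidinone through the mixed anhydride (LiCl/Et3N variant); the auxiliary attacks the unhindered carbonyl and no stereocentre is touched.

Step 4
Reactants: 7 (4R)-4-benzyl-3-{3-[4-(benzyloxy)-3,5-dimethoxyphenyl]propanoyl}-1,3-oxazolidin-2-one; 8 benzyl chloromethyl ether
Product: 10 (4R)-4-benzyl-3-[(2S)-3-(benzyloxy)-2-{[4-(benzyloxy)-3,5-dimethoxyphenyl]methyl}propanoyl]-1,3-oxazolidin-2-one, via chlorotitanium enolate 9 (not isolated)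
Conditions: TiCl4, i-Pr2NEt, CH2Cl2, 0 °C; then 8, 0 °C
Reagents that add atoms: none
Why: Auxiliary-controlled (Evans-type) alkylation of the chelated chlorotitanium (Z)-enolate by the oxocarbenium ion from 8; the benzyl group of the (R)-auxiliary shields one enolate face, so C9' enters from the other and the new centre (the future C3) should be 2S.

Step 5
Reactants: 10 (4R)-4-benzyl-3-[(2S)-3-(benzyloxy)-2-{[4-(benzyloxy)-3,5-dimethoxyphenyl]methyl}propanoyl]-1,3-oxazolidin-2-one
Product: 11 (2R)-3-(benzyloxy)-2-{[4-(benzyloxy)-3,5-dimethoxyphenyl]methyl}propan-1-ol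
Conditions: LiBH4, MeOH (1 equiv), THF, 0 °C
Reagents that add atoms: none
Why: Reductive cleavage of the N-acyl oxazolidinone by borohydride; the α-centre is not enolised, the auxiliary is recovered, and the descriptor changes only because the priorities change.

Step 6
Reactants: 11 (2R)-3-(benzyloxy)-2-{[4-(benzyloxy)-3,5-dimethoxyphenyl]methyl}propan-1-ol
Product: 12 (2S)-3-(benzyloxy)-2-{[4-(benzyloxy)-3,5-dimethoxyphenyl]methyl}propanal
Conditions: Dess–Martin periodinane, NaHCO3, CH2Cl2, 0 °C to rt
Reagents that add atoms: none
Why: Dess–Martin oxidation under buffered, non-basic conditions, which should leave the α-stereocentre and the β-benzyloxy group intact; the aldehyde is used at once.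

Step 7
Reactants: 12 (2S)-3-(benzyloxy)-2-{[4-(benzyloxy)-3,5-dimethoxyphenyl]methyl}propanal
Product: 13 2-(benzyloxy)-5-[(2R,3E)-2-[(benzyloxy)methyl]-4-iodobut-3-en-1-yl]-1,3-dimethoxybenzene
Conditions: CrCl2, CHI3, 1,4-dioxane/THF, 0 °C to rt
Reagents that add atoms: iodoform, IC(I)I
Why: Takai olefination; the gem-dichromium reagent adds to the aldehyde and eliminates anti to give the (E)-alkenyl iodide, under conditions that are not basic enough to epimerise the α-centre.

Step 8
Reactants: 13 2-(benzyloxy)-5-[(2R,3E)-2-[(benzyloxy)methyl]-4-iodobut-3-en-1-yl]-1,3-dimethoxybenzene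
Product: 14 [(2E,4R)-4-[(benzyloxy)methyl]-5-[4-(benzyloxy)-3,5-dimethoxyphenyl]pent-2-en-1-yl]trimethylsilane
Conditions: Me3SiCH2MgCl, Pd(PPh3)4 (cat.), THF, 0 °C to rt
Reagents that add atoms: (trimethylsilyl)methylmagnesium chloride, C[Si](C)(C)C[Mg]Cl
Why: Kumada coupling of an alkenyl iodide with a Grignard reagent that has no β-hydrogen; oxidative addition and reductive elimination retain the (E)-geometry.

Step 9
Reactants: 15 syringaldehyde
Product: 16 4-(benzyloxy)-3,5-dimethoxybenzaldehyde
Conditions: BnBr, K2CO3, DMF, rt
Reagents that add atoms: benzyl bromide, BrCc1ccccc1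
Why: Williamson ether synthesis on the acidic phenol; masking it keeps the Lewis acid of step 10 free and protects ring C from periodate in step 11.

Step 10
Reactants: 14 [(2E,4R)-4-[(benzyloxy)methyl]-5-[4-(benzyloxy)-3,5-dimethoxyphenyl]pent-2-en-1-yl]trimethylsilane; 16 4-(benzyloxy)-3,5-dimethoxybenzaldehyde
Product: 19 (1S,2R,3R)-7-(benzyloxy)-1-[4-(benzyloxy)-3,5-dimethoxyphenyl]-3-[(benzyloxy)methyl]-2-ethenyl-6,8-dimethoxy-1,2,3,4-tetrahydronaphthalene, via diarylmethanol 17 (not isolated), via diarylmethyl cation 18 (not isolated)
Conditions: BF3·OEt2 (2 equiv), 4 Å MS, CH2Cl2, −40 to 0 °C (16 limiting)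
Reagents that add atoms: none
Why: Proposed new method: BF3-activated 16 should be attacked at its carbonyl carbon by ring A of 14 at either of the two equivalent free positions (each ortho to one OMe and para to the other), the diarylmethanol 17 should ionise at once to the diarylmethyl cation 18, and the γ-carbon of the tethered allylsilane should capture C1 with loss of silicon, so that C1–C8a and C1–C2 form in one flask; the closest known reaction types are the acid-mediated Friedel–Crafts hydroxyalkylation of electron-rich arenes by aromatic aldehydes and the intramolecular Hosomi–Sakurai capture of diarylmethyl cations. Ring B closes in a six-membered cation–olefin cyclisation in which the alkene stays outside the new ring (6-exo with respect to the alkene), through a chair-like transition state. C2 is set by the C3 centre: CH2OBn sits equatorial, the C3–H bond eclipses the alkene (the minimum of allylic 1,3-strain) and the incipient vinyl group is therefore equatorial and trans to C9'; the (E)-geometry keeps CH2SiMe3, which must lie anti to the forming bond, away from C9'. C1 is set in the same transition state: ring C, coplanar with the cation, takes the position anti to the C2–C3 bond and flanked by hydrogen, which should give the 1,2-trans and hence the 1S,2R,3R isomer. The selectivity the step needs is arylation of the aldehyde before allylation; ring A, an alkylated 1,3-dimethoxybenzene, is a stronger π-nucleophile than a γ-branched allyltrimethylsilane, and should some allylation come first, ionisation of the benzylic alcohol and Friedel–Crafts closure would still give the same ring constitution. Intramolecular capture of 18 should outrun a second intermolecular arylation, and keeping 16 limiting, together with the twisting of the C8 methoxy group out of conjugation once C8a is substituted, should hold back further hydroxyalkylation of 19.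

Step 11
Reactants: 19 (1S,2R,3R)-7-(benzyloxy)-1-[4-(benzyloxy)-3,5-dimethoxyphenyl]-3-[(benzyloxy)methyl]-2-ethenyl-6,8-dimethoxy-1,2,3,4-tetrahydronaphthalene
Product: 21 (1S,2R,3R)-7-(benzyloxy)-1-[4-(benzyloxy)-3,5-dimethoxyphenyl]-3-[(benzyloxy)methyl]-6,8-dimethoxy-1,2,3,4-tetrahydronaphthalene-2-carbaldehyde, via 1,2-diol 20 (not isolated)
Conditions: OsO4 (cat.), NaIO4, 2,6-lutidine, 1,4-dioxane/H2O, rt
Reagents that add atoms: osmium tetroxide, O=[Os](=O)(=O)=O; sodium periodate, [Na+].[O-]I(=O)(=O)=O
Why: Lemieux–Johnson oxidation (dihydroxylation, then glycol cleavage) of the only alkene; with all phenols benzylated the arenes should tolerate periodate, and the equatorial aldehyde is the stable epimer at C2.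

Step 12
Reactants: 21 (1S,2R,3R)-7-(benzyloxy)-1-[4-(benzyloxy)-3,5-dimethoxyphenyl]-3-[(benzyloxy)methyl]-6,8-dimethoxy-1,2,3,4-tetrahydronaphthalene-2-carbaldehyde
Product: 22 [(1S,2R,3R)-7-(benzyloxy)-1-[4-(benzyloxy)-3,5-dimethoxyphenyl]-3-[(benzyloxy)methyl]-6,8-dimethoxy-1,2,3,4-tetrahydronaphthalen-2-yl]methanol
Conditions: NaBH4, MeOH/THF, 0 °C
Reagents that add atoms: none
Why: Borohydride reduction of the aldehyde to the C9 alcohol; no other group is reducible and no stereocentre is affected.

Step 13
Reactants: 22 [(1S,2R,3R)-7-(benzyloxy)-1-[4-(benzyloxy)-3,5-dimethoxyphenyl]-3-[(benzyloxy)methyl]-6,8-dimethoxy-1,2,3,4-tetrahydronaphthalen-2-yl]methanol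
Product: 23 4-[(1S,2R,3R)-7-hydroxy-2,3-bis(hydroxymethyl)-6,8-dimethoxy-1,2,3,4-tetrahydronaphthalen-1-yl]-2,6-dimethoxyphenol
Conditions: H2 (1 atm), Pd/C, MeOH/EtOAc, rt
Reagents that add atoms: none
Why: Hydrogenolysis of the two aryl benzyl ethers and the alkyl benzyl ether; the ring C–H and C–aryl bonds at C1 and C4 are not cleaved under these conditions, and the phenols are released in a reducing medium.

## Compound list

1 | sinapic acid, (E)-3-(4-hydroxy-3,5-dimethoxyphenyl)prop-2-enoic acid | COc1cc(/C=C/C(=O)O)cc(OC)c1O | starting material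
2 | 3-(4-hydroxy-3,5-dimethoxyphenyl)propanoic acid | COc1cc(CCC(=O)O)cc(OC)c1O | intermediate
3 | benzyl 3-[4-(benzyloxy)-3,5-dimethoxyphenyl]propanoate | COc1cc(CCC(=O)OCc2ccccc2)cc(OC)c1OCc1ccccc1 | intermediate (not isolated)
4 | 3-[4-(benzyloxy)-3,5-dimethoxyphenyl]propanoic acid | COc1cc(CCC(=O)O)cc(OC)c1OCc1ccccc1 | intermediate
5 | (R)-4-benzyl-2-oxazolidinone | O=C1N[C@H](Cc2ccccc2)CO1 | starting material
6 | mixed anhydride of 4 with pivalic acid | COc1cc(CCC(=O)OC(=O)C(C)(C)C)cc(OC)c1OCc1ccccc1 | intermediate (not isolated)
7 | (4R)-4-benzyl-3-{3-[4-(benzyloxy)-3,5-dimethoxyphenyl]propanoyl}-1,3-oxazolidin-2-one | O=C1OC[C@@H](Cc2ccccc2)N1C(=O)CCc1cc(OC)c(OCc2ccccc2)c(OC)c1 | intermediate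
8 | benzyl chloromethyl ether | ClCOCc1ccccc1 | starting material
9 | trichlorotitanium (Z)-enolate of 7 | O=C1OC[C@@H](Cc2ccccc2)N1/C(O[Ti](Cl)(Cl)Cl)=C/Cc1cc(OC)c(OCc2ccccc2)c(OC)c1 | intermediate (not isolated)
10 | (4R)-4-benzyl-3-[(2S)-3-(benzyloxy)-2-{[4-(benzyloxy)-3,5-dimethoxyphenyl]methyl}propanoyl]-1,3-oxazolidin-2-one | O=C1OC[C@@H](Cc2ccccc2)N1C(=O)[C@H](COCc1ccccc1)Cc1cc(OC)c(OCc2ccccc2)c(OC)c1 | intermediate
11 | (2R)-3-(benzyloxy)-2-{[4-(benzyloxy)-3,5-dimethoxyphenyl]methyl}propan-1-ol | OC[C@H](COCc1ccccc1)Cc1cc(OC)c(OCc2ccccc2)c(OC)c1 | intermediate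
12 | (2S)-3-(benzyloxy)-2-{[4-(benzyloxy)-3,5-dimethoxyphenyl]methyl}propanal | O=C[C@H](COCc1ccccc1)Cc1cc(OC)c(OCc2ccccc2)c(OC)c1 | intermediate
13 | 2-(benzyloxy)-5-[(2R,3E)-2-[(benzyloxy)methyl]-4-iodobut-3-en-1-yl]-1,3-dimethoxybenzene | I/C=C/[C@H](COCc1ccccc1)Cc1cc(OC)c(OCc2ccccc2)c(OC)c1 | intermediate
14 | [(2E,4R)-4-[(benzyloxy)methyl]-5-[4-(benzyloxy)-3,5-dimethoxyphenyl]pent-2-en-1-yl]trimethylsilane | C[Si](C)(C)C/C=C/[C@H](COCc1ccccc1)Cc1cc(OC)c(OCc2ccccc2)c(OC)c1 | intermediate
15 | syringaldehyde, 4-hydroxy-3,5-dimethoxybenzaldehyde | COc1cc(C=O)cc(OC)c1O | starting material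
16 | 4-(benzyloxy)-3,5-dimethoxybenzaldehyde | COc1cc(C=O)cc(OC)c1OCc1ccccc1 | intermediate
17 | diarylmethanol: 14 carrying at one ring A position ortho to the side chain a CH(OH)[4-(benzyloxy)-3,5-dimethoxyphenyl] group, both carbinol epimers | C[Si](C)(C)C/C=C/[C@H](COCc1ccccc1)Cc1cc(OC)c(OCc2ccccc2)c(OC)c1C(O)c1cc(OC)c(OCc2ccccc2)c(OC)c1 | intermediate (not isolated)
18 | diarylmethyl cation formed from 17 by loss of hydroxide | C[Si](C)(C)C/C=C/[C@H](COCc1ccccc1)Cc1cc(OC)c(OCc2ccccc2)c(OC)c1[CH+]c1cc(OC)c(OCc2ccccc2)c(OC)c1 | intermediate (not isolated)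
19 | (1S,2R,3R)-7-(benzyloxy)-1-[4-(benzyloxy)-3,5-dimethoxyphenyl]-3-[(benzyloxy)methyl]-2-ethenyl-6,8-dimethoxy-1,2,3,4-tetrahydronaphthalene | COc1cc([C@H]2c3c(cc(OC)c(OCc4ccccc4)c3OC)C[C@@H](COCc3ccccc3)[C@@H]2C=C)cc(OC)c1OCc1ccccc1 | intermediate
20 | 1-[(1S,2R,3R)-7-(benzyloxy)-1-[4-(benzyloxy)-3,5-dimethoxyphenyl]-3-[(benzyloxy)methyl]-6,8-dimethoxy-1,2,3,4-tetrahydronaphthalen-2-yl]ethane-1,2-diol, both carbinol epimers | COc1cc([C@H]2c3c(cc(OC)c(OCc4ccccc4)c3OC)C[C@@H](COCc3ccccc3)[C@@H]2C(O)CO)cc(OC)c1OCc1ccccc1 | intermediate (not isolated)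
21 | (1S,2R,3R)-7-(benzyloxy)-1-[4-(benzyloxy)-3,5-dimethoxyphenyl]-3-[(benzyloxy)methyl]-6,8-dimethoxy-1,2,3,4-tetrahydronaphthalene-2-carbaldehyde | COc1cc([C@H]2c3c(cc(OC)c(OCc4ccccc4)c3OC)C[C@@H](COCc3ccccc3)[C@@H]2C=O)cc(OC)c1OCc1ccccc1 | intermediate
22 | [(1S,2R,3R)-7-(benzyloxy)-1-[4-(benzyloxy)-3,5-dimethoxyphenyl]-3-[(benzyloxy)methyl]-6,8-dimethoxy-1,2,3,4-tetrahydronaphthalen-2-yl]methanol | COc1cc([C@H]2c3c(cc(OC)c(OCc4ccccc4)c3OC)C[C@@H](COCc3ccccc3)[C@@H]2CO)cc(OC)c1OCc1ccccc1 | intermediate
23 | 4-[(1S,2R,3R)-7-hydroxy-2,3-bis(hydroxymethyl)-6,8-dimethoxy-1,2,3,4-tetrahydronaphthalen-1-yl]-2,6-dimethoxyphenol | COc1cc([C@H]2c3c(cc(OC)c(O)c3OC)C[C@@H](CO)[C@@H]2CO)cc(OC)c1O | target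

## Step count and least certain steps

Total: 13 steps. Longest linear sequence: 12 steps (steps 1–8 and 10–13, from sinapic acid).

**Step 10 (key step, proposed new method).**
- Most likely failures: allylation of the aldehyde ahead of arylation, which would remove the relay from C3 to C2; further hydroxyalkylation of the still-activated positions of the product; or protodesilylation of 14 by protic acid formed in the flask. The facial choice at C1 beside the peri methoxy group is a further uncertainty.
- Fallback (known chemistry, fixes the order of bond formation): the route is left at alkenyl iodide 13 and rejoined at 17 and 19. Bromination of ring A of 13 with NBS in MeCN at 0 °C should give the aryl bromide 2-(benzyloxy)-4-bromo-5-[(2R,3E)-2-[(benzyloxy)methyl]-4-iodobut-3-en-1-yl]-1,3-dimethoxybenzene F1, since both free positions are equivalent. The Kumada coupling of step 8, which selects the alkenyl iodide over the hindered aryl bromide, should give the bromo allylsilane {(2E,4R)-4-[(benzyloxy)methyl]-5-[4-(benzyloxy)-2-bromo-3,5-dimethoxyphenyl]pent-2-en-1-yl}trimethylsilane F2. Bromine–lithium exchange with n-BuLi in THF at −78 °C should give the corresponding aryllithium F3, which adds to aldehyde 16 to give diarylmethanol 17, now isolated. BF3·OEt2 in CH2Cl2 at −78 °C then ionises 17, and intramolecular Hosomi–Sakurai closure returns the route to 19.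

**Step 7 (Takai olefination).**
- Most likely failures: incomplete (E)-selectivity, and partial loss of configuration or β-elimination at the α-branched, β-alkoxy aldehyde during a slow reaction with the Lewis-acidic chromium salts.
- Fallback: the route is left at aldehyde 12 and rejoined at 13. Homologation with the Ohira–Bestmann reagent (K2CO3, MeOH, 0 °C) should give the terminal alkyne 2-(benzyloxy)-5-[(2R)-2-[(benzyloxy)methyl]but-3-yn-1-yl]-1,3-dimethoxybenzene F4. Syn hydrozirconation with Cp2Zr(H)Cl in THF gives the (E)-alkenylzirconocene chloride F5, and iodine cleaves the C–Zr bond with retention to give 13 as a single geometric isomer.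

**Step 11 (Lemieux–Johnson oxidation).**
- Most likely failures: over-oxidation, either attack on the two trialkoxyarene rings during long exposure to osmium and periodate together, or α-hydroxylation of the aldehyde.
- Fallback: the route is left at 19 and rejoined at 21 with the two oxidations separated. Dihydroxylation with OsO4 (cat.) and N-methylmorpholine N-oxide in acetone/H2O gives diol 20, which is isolated. Brief glycol cleavage with NaIO4 on silica gel in CH2Cl2 then gives 21, so the arenes never meet osmium and periodate together. This detour makes no compound outside the list (F0).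

**Step 13 (global hydrogenolysis).**
- Most likely failure: incomplete cleavage of the hindered primary alkyl benzyl ether at C9' after the two aryl ethers have gone, leaving a polar, oxidation-prone partly deprotected mixture.
- Fallback: the route is left at 22 and rejoined at 23 by Lewis-acid debenzylation with BCl3 and pentamethylbenzene as benzyl-cation trap in CH2Cl2 at −78 °C. This cleaves aryl and alkyl benzyl ethers without hydrogen and should spare the aryl methyl ethers at that temperature. It makes no compound outside the list (F0).

## Further compounds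

F1 | step 10 | 2-(benzyloxy)-4-bromo-5-[(2R,3E)-2-[(benzyloxy)methyl]-4-iodobut-3-en-1-yl]-1,3-dimethoxybenzene | I/C=C/[C@H](COCc1ccccc1)Cc1cc(OC)c(OCc2ccccc2)c(OC)c1Br
F2 | step 10 | {(2E,4R)-4-[(benzyloxy)methyl]-5-[4-(benzyloxy)-2-bromo-3,5-dimethoxyphenyl]pent-2-en-1-yl}trimethylsilane | C[Si](C)(C)C/C=C/[C@H](COCc1ccccc1)Cc1cc(OC)c(OCc2ccccc2)c(OC)c1Br
F3 | step 10 | aryllithium from F2 (lithium in place of bromine) | C[Si](C)(C)C/C=C/[C@H](COCc1ccccc1)Cc1cc(OC)c(OCc2ccccc2)c(OC)c1[Li]
F4 | step 7 | 2-(benzyloxy)-5-[(2R)-2-[(benzyloxy)methyl]but-3-yn-1-yl]-1,3-dimethoxybenzene | C#C[C@H](COCc1ccccc1)Cc1cc(OC)c(OCc2ccccc2)c(OC)c1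
F5 | step 7 | (E)-alkenylzirconocene chloride from F4 | Cl[Zr](/C=C/[C@H](COCc1ccccc1)Cc1cc(OC)c(OCc2ccccc2)c(OC)c1)(C1C=CC=C1)C1C=CC=C1
F0 | step 11 | none | none
F0 | step 13 | none | none
A1 | alternative 1 | isoxazoline-fused 1-aryltetralin (C4=N–O–C9' bridge), C1, C2 and C3 configured as in the target, phenols and C9 hydroxyl as benzyl ethers | COc1cc([C@H]2c3c(cc(OC)c(OCc4ccccc4)c3OC)C5=NOC[C@H]5[C@@H]2COCc2ccccc2)cc(OC)c1OCc1ccccc1
A2 | alternative 1 | ring A aldoxime carrying at its ortho position the C1 diarylmethine, with C2 bearing CH2OBn and a vinyl group | COc1cc([C@@H](c2c(C=NO)cc(OC)c(OCc3ccccc3)c2OC)[C@@H](COCc2ccccc2)C=C)cc(OC)c1OCc1ccccc1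
A3 | alternative 2 | methyl (3S)-7-(benzyloxy)-1-[4-(benzyloxy)-3,5-dimethoxyphenyl]-3-ethenyl-6,8-dimethoxy-3,4-dihydronaphthalene-2-carboxylate | COc1cc(C2=C(C(=O)OC)[C@H](C=C)Cc3cc(OC)c(OCc4ccccc4)c(OC)c32)cc(OC)c1OCc1ccccc1
A4 | alternative 2 | {3-(benzyloxy)-2,4-dimethoxy-6-[(2E)-4-methoxybut-2-en-1-yl]phenyl}boronic acid | OB(O)c1c(C/C=C/COC)cc(OC)c(OCc2ccccc2)c1OC
A5 | alternative 2 | methyl 3-[4-(benzyloxy)-3,5-dimethoxyphenyl]prop-2-ynoate | COC(=O)C#Cc1cc(OC)c(OCc2ccccc2)c(OC)c1
A6 | alternative 3 | bis[(2S)-1-methoxy-1-oxopropan-2-yl] (1S,2R,3R)-7-(benzyloxy)-1-[4-(benzyloxy)-3,5-dimethoxyphenyl]-6,8-dimethoxy-1,2,3,4-tetrahydronaphthalene-2,3-dicarboxylate | COc1cc([C@H]2c3c(cc(OC)c(OCc4ccccc4)c3OC)C[C@@H](C(=O)O[C@@H](C)C(=O)OC)[C@@H]2C(=O)O[C@@H](C)C(=O)OC)cc(OC)c1OCc1ccccc1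
A7 | alternative 3 | racemic 4-(benzyloxy)-7-[4-(benzyloxy)-3,5-dimethoxyphenyl]-3,5-dimethoxybicyclo[4.2.0]octa-1,3,5-triene | COc1cc(C2Cc3cc(OC)c(OCc4ccccc4)c(OC)c32)cc(OC)c1OCc1ccccc1
A8 | alternative 3 | bis[(2S)-1-methoxy-1-oxopropan-2-yl] (2E)-but-2-enedioate | COC(=O)[C@H](C)OC(=O)/C=C/C(=O)O[C@@H](C)C(=O)OC
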